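**Retrosynthetic overview**
- Rings A and B are bought intact as 2',3'-dimethoxyacetophenone (1) and 3,4,5-trimethoxybenzoic acid (2); only the pyranone ring C is built.
- Key disconnection: the aryl C8a–O1 bond, made by a direct ketone-directed ortho-C–H aroyloxylation of 1 with 2 to give aryl ester 3 (new method).
- C2–C3 comes from a Baker–Venkataraman O→C acyl shift (3 → diketone 4); O1–C2 comes from cyclodehydration (4 → 5), which closes ring C last.

Assumption: Cerosilin B has no stereocentre and no stereogenic double bond, so "the single enantiomer" is the achiral compound itself and no stereocontrol is needed.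

**Step 1**
Reactants: 1 1-(2,3-dimethoxyphenyl)ethan-1-one (2',3'-dimethoxyacetophenone); 2 3,4,5-trimethoxybenzoic acid
Product: 3 2-acetyl-3,4-dimethoxyphenyl 3,4,5-trimethoxybenzoate
Conditions: 2 (1.5 equiv), [RuCl2(p-cymene)]2 (5 mol%), AgSbF6 (20 mol%), (NH4)2S2O8 (2.0 equiv), DCE, 100 °C, 24 h; NaHCO3 wash removes excess 2
Reagents that add atoms: none
Why: Proposed new method: a cationic Ru(II) κ2-3,4,5-trimethoxybenzoate (from the chloride dimer, AgSbF6 and 2) binds the ketone oxygen and undergoes carboxylate-assisted ruthenation at C6'–H, the only free ortho position (C2' carries OMe) and one activated by the para 3'-OMe, to give a five-membered ruthenacycle; persulfate oxidises this to Ru(IV), and C–O reductive elimination with the bound aroate forms the aryl ester and returns Ru(II). The closest known reaction types are Ru(II)-catalysed amide-directed ortho-C–H benzoxylation of anilides and benzamides with aromatic acids and persulfate, and Ru- or Pd-catalysed ketone-directed ortho-C–H trifluoroacetoxylation in TFA/TFAA; the new element is a weakly coordinating ketone directing an aroyloxylation with an electron-rich benzoic acid outside the TFA manifold.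

**Step 2**
Reactants: 3 2-acetyl-3,4-dimethoxyphenyl 3,4,5-trimethoxybenzoate
Product: 5 Cerosilin B [5,6-dimethoxy-2-(3,4,5-trimethoxyphenyl)-4H-chromen-4-one], via phenolic diketone 4 (not isolated)
Conditions: KOtBu (2.5 equiv), THF, 0 °C→rt, 2 h; then AcOH, conc. H2SO4 (4 equiv), 95 °C, 1 h
Reagents that add atoms: none
Why: Baker–Venkataraman rearrangement (the methyl ketone enolate attacks the neighbouring aryl ester through a six-membered transition state to give the o-hydroxyaryl 1,3-diketone) followed by acid-catalysed cyclodehydration (phenol OH adds to the B-ring carbonyl, water is lost) gives the flavone; no stereocentre is formed and the methyl ethers survive short heating in H2SO4/AcOH.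

**Compound list**
1 | 1-(2,3-dimethoxyphenyl)ethan-1-one (2',3'-dimethoxyacetophenone) | CC(=O)c1cccc(OC)c1OC | starting material
2 | 3,4,5-trimethoxybenzoic acid | COc1cc(C(=O)O)cc(OC)c1OC | starting material
3 | 2-acetyl-3,4-dimethoxyphenyl 3,4,5-trimethoxybenzoate | CC(=O)c1c(OC(=O)c2cc(OC)c(OC)c(OC)c2)ccc(OC)c1OC | intermediate
4 | 1-(6-hydroxy-2,3-dimethoxyphenyl)-3-(3,4,5-trimethoxyphenyl)propane-1,3-dione (formed as its potassium salt) | COc1cc(C(=O)CC(=O)c2c(O)ccc(OC)c2OC)cc(OC)c1OC | intermediate (not isolated)
5 | Cerosilin B, 5,6-dimethoxy-2-(3,4,5-trimethoxyphenyl)-4H-chromen-4-one | COc1cc(-c2cc(=O)c3c(OC)c(OC)ccc3o2)cc(OC)c1OC | target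

**Step count**
Total steps: 2. Longest linear sequence: 2 (1 → 3 → 5).

**Steps most likely to fail**
The route has only two steps, so the ranking covers step 1 and the two stages of step 2 separately.

1. Step 1 (the proposed new C–H aroyloxylation). Risks are weak ketone binding to Ru without TFA, competing carboxylate-directed metalation of 2, and persulfate oxidation of the electron-rich rings. The fallback uses known chemistry, sets out from 1 and comes back at 3. Ketone 1 is oxygenated at C6' under the established trifluoroacetate conditions (Pd(TFA)2 5 mol% or [RuCl2(p-cymene)]2 2.5 mol%, K2S2O8, TFA/TFAA 9:1, 50–80 °C) to give 2-acetyl-3,4-dimethoxyphenyl trifluoroacetate F1. Aqueous NaHCO3 work-up hydrolyses this to 1-(6-hydroxy-2,3-dimethoxyphenyl)ethan-1-one F2. Acid 2 is converted with oxalyl chloride and catalytic DMF into 3,4,5-trimethoxybenzoyl chloride F3. F2 and F3 (pyridine, cat. DMAP, CH2Cl2, 0 °C→rt) then give ester 3.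

2. Step 2, first stage (Baker–Venkataraman shift). The acetyl group is flanked by two ortho substituents, and tert-butoxide may cleave the aryl ester instead. The fallback sets out from 3 and comes back at 5, replacing the Claisen-type C–C formation by an intramolecular ester Wittig olefination. Selective α-bromination of 3 (CuBr2, EtOAc/CHCl3, reflux) gives 2-(2-bromoacetyl)-3,4-dimethoxyphenyl 3,4,5-trimethoxybenzoate F4. PPh3 in MeCN gives the phosphonium salt {2-[3,4-dimethoxy-6-(3,4,5-trimethoxybenzoyloxy)phenyl]-2-oxoethyl}triphenylphosphonium bromide F5. Aqueous Na2CO3 liberates the stabilised ylide 3,4-dimethoxy-2-[(triphenylphosphoranylidene)acetyl]phenyl 3,4,5-trimethoxybenzoate F6. In refluxing toluene F6 olefinates its own ester carbonyl and delivers 5 directly.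

3. Step 2, second stage (acid cyclodehydration). Risks are stalling at the 2-hydroxyflavanone, retro-Claisen cleavage of 4, or partial loss of the 5-O-methyl group in hot acid. The fallback sets out from 3 and comes back at 5 by the chalcone route, which avoids strong acid. Methanolysis of 3 (K2CO3, MeOH, rt) gives the phenol F2, the same compound as in the first fallback. Claisen–Schmidt condensation of F2 with purchased 3,4,5-trimethoxybenzaldehyde F7 (KOH, EtOH, rt) gives (E)-1-(6-hydroxy-2,3-dimethoxyphenyl)-3-(3,4,5-trimethoxyphenyl)prop-2-en-1-one F8. Oxidative cyclisation of F8 (I2 cat., DMSO, 130 °C) gives 5.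

**Further compounds**
F1 | step 1 | 2-acetyl-3,4-dimethoxyphenyl trifluoroacetate | CC(=O)c1c(OC(=O)C(F)(F)F)ccc(OC)c1OC
F2 | step 1 | 1-(6-hydroxy-2,3-dimethoxyphenyl)ethan-1-one | CC(=O)c1c(O)ccc(OC)c1OC
F3 | step 1 | 3,4,5-trimethoxybenzoyl chloride | COc1cc(C(=O)Cl)cc(OC)c1OC
F4 | step 2 | 2-(2-bromoacetyl)-3,4-dimethoxyphenyl 3,4,5-trimethoxybenzoate | O=C(CBr)c1c(OC(=O)c2cc(OC)c(OC)c(OC)c2)ccc(OC)c1OC
F5 | step 2 | {2-[3,4-dimethoxy-6-(3,4,5-trimethoxybenzoyloxy)phenyl]-2-oxoethyl}triphenylphosphonium bromide | [Br-].O=C(C[P+](c1ccccc1)(c1ccccc1)c1ccccc1)c1c(OC(=O)c2cc(OC)c(OC)c(OC)c2)ccc(OC)c1OC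
F6 | step 2 | 3,4-dimethoxy-2-[(triphenylphosphoranylidene)acetyl]phenyl 3,4,5-trimethoxybenzoate | O=C(C=P(c1ccccc1)(c1ccccc1)c1ccccc1)c1c(OC(=O)c2cc(OC)c(OC)c(OC)c2)ccc(OC)c1OC
F7 | step 2 | 3,4,5-trimethoxybenzaldehyde (purchased) | COc1cc(C=O)cc(OC)c1OC
F8 | step 2 | (E)-1-(6-hydroxy-2,3-dimethoxyphenyl)-3-(3,4,5-trimethoxyphenyl)prop-2-en-1-one | COc1cc(/C=C/C(=O)c2c(O)ccc(OC)c2OC)cc(OC)c1OC
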